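**Assumption:** paratocarpin B has no stereocentre, so "single enantiomer" is read as the one achiral compound drawn, whose only stereo-element is the (E)-enone.

## Retrosynthetic overview

1. Carbon sources: 2,4-dihydroxyacetophenone 1 and prenyl bromide 2 give C-prenyl ketone 3; 4-hydroxybenzaldehyde 4 and 2 give C-prenyl aldehyde 5 (direct nuclear prenylation, as a prenyltransferase would do).
2. Enone C=C: protecting-group-free Claisen–Schmidt condensation of 3 with 5 (through aldol adduct 6) gives kanzonol C 7, the presumed biogenetic precursor.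
3. Key disconnection, kept for the last step: the pyran O–C(CH3)2 bond is opened to ring A ortho-quinone methide 8, formed from 7 by site-selective dehydrogenation of the ring A prenyl group while the ring B prenylphenol stays untouched; 8 closes to paratocarpin B 9.
4. Ring order: rings A and B are bought; the pyran ring is the only ring made, and it is formed last by oxa-6π electrocyclisation.

## Route

Step 1
Reactants: 1 2,4-dihydroxyacetophenone; 2 prenyl bromide (1-bromo-3-methylbut-2-ene)
Product: 3 C-prenyl ketone 1-[2,4-dihydroxy-3-(3-methylbut-2-en-1-yl)phenyl]ethan-1-one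
Conditions: KOH (10% aq, 2 equiv), 2 (1.0 equiv) added at 0 °C, then rt, 6 h; dil. HCl; chromatography
Reagents that add atoms: none
Why: Nuclear prenylation (phenoxide C-alkylation) in water, where hydrogen bonding shields the phenoxide oxygen, puts the allyl group mainly on C3, the carbon ortho to both oxygens, and the 5-prenyl, 3,5-diprenyl and O-prenyl by-products are removed by chromatography; no stereocentre is formed.

Step 2
Reactants: 4 4-hydroxybenzaldehyde; 2 prenyl bromide (1-bromo-3-methylbut-2-ene)
Product: 5 C-prenyl aldehyde 4-hydroxy-3-(3-methylbut-2-en-1-yl)benzaldehyde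
Conditions: KOH (aq, 1.1 equiv), 2 (1.0 equiv), rt, 24 h; dil. HCl; chromatography
Reagents that add atoms: none
Why: The same aqueous-alkali phenoxide C-alkylation (nuclear prenylation) takes prenyl bromide at an ortho carbon and rearomatises, the two ortho positions being equivalent so only one C-prenyl isomer can form beside separable O-prenyl ether and diprenyl material; no stereocentre is formed.

Step 3
Reactants: 3 C-prenyl ketone; 5 C-prenyl aldehyde
Product: 7 kanzonol C (E)-1-[2,4-dihydroxy-3-(3-methylbut-2-en-1-yl)phenyl]-3-[4-hydroxy-3-(3-methylbut-2-en-1-yl)phenyl]prop-2-en-1-one, via racemic β-hydroxy ketone aldol adduct 6 (not isolated)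
Conditions: LiN(SiMe3)2 (5.5 equiv), THF, −78 °C → rt, 24 h; then 1 M HCl, 0 °C
Reagents that add atoms: none
Why: Claisen–Schmidt (aldol) condensation of the lithium enolate bis-phenoxide of 3 with the lithium phenoxide of 5 works without protecting groups because the soluble amide base makes the enolate quantitatively, and E1cB loss of hydroxide from 6 erases its carbinol stereocentre and gives the conjugated (E)-enone under thermodynamic control.

Step 4
Reactants: 7 kanzonol C
Product: 9 paratocarpin B (E)-1-(5-hydroxy-2,2-dimethyl-2H-chromen-6-yl)-3-[4-hydroxy-3-(3-methylbut-2-en-1-yl)phenyl]prop-2-en-1-one, via ring A ortho-quinone methide 8 (not isolated)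
Conditions: DDQ (1.0 equiv, added over 1 h), dry 1,4-dioxane, rt, 3 h
Reagents that add atoms: none
Why: Proposed new method: DDQ takes hydride from the benzylic-allylic CH2 of the ring A prenyl group, whose cation is flanked by two oxygen donors whereas the ring B prenyl has only one, loss of the 4'-OH proton gives ortho-quinone methide 8, and thermal oxa-6π electrocyclisation closes the pyran ring through the non-chelated 4'-oxygen (the 2'-OH stays hydrogen-bonded to the carbonyl), the closest known reaction type being the DDQ dehydrogenative cyclisation of a single ortho-prenylphenol to a 2,2-dimethyl-2H-chromene; no stereocentre is formed and the (E)-enone is untouched.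

## Compound list

1 | 2,4-dihydroxyacetophenone | CC(=O)c1ccc(O)cc1O | starting material
2 | prenyl bromide (1-bromo-3-methylbut-2-ene) | CC(C)=CCBr | starting material
3 | 1-[2,4-dihydroxy-3-(3-methylbut-2-en-1-yl)phenyl]ethan-1-one | CC(=O)c1ccc(O)c(CC=C(C)C)c1O | intermediate
4 | 4-hydroxybenzaldehyde | O=Cc1ccc(O)cc1 | starting material
5 | 4-hydroxy-3-(3-methylbut-2-en-1-yl)benzaldehyde | CC(C)=CCc1cc(C=O)ccc1O | intermediate
6 | racemic aldol adduct 1-[2,4-dihydroxy-3-(3-methylbut-2-en-1-yl)phenyl]-3-hydroxy-3-[4-hydroxy-3-(3-methylbut-2-en-1-yl)phenyl]propan-1-one (drawn neutral, not isolated) | CC(C)=CCc1cc(C(O)CC(=O)c2ccc(O)c(CC=C(C)C)c2O)ccc1O | intermediate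
7 | kanzonol C, (E)-1-[2,4-dihydroxy-3-(3-methylbut-2-en-1-yl)phenyl]-3-[4-hydroxy-3-(3-methylbut-2-en-1-yl)phenyl]prop-2-en-1-one | CC(C)=CCc1cc(/C=C/C(=O)c2ccc(O)c(CC=C(C)C)c2O)ccc1O | intermediate
8 | ring A ortho-quinone methide, (6Z)-5-hydroxy-4-{(2E)-3-[4-hydroxy-3-(3-methylbut-2-en-1-yl)phenyl]prop-2-enoyl}-6-(3-methylbut-2-en-1-ylidene)cyclohexa-2,4-dien-1-one (not isolated) | CC(C)=CCc1cc(/C=C/C(=O)C2=C(O)/C(=C/C=C(C)C)C(=O)C=C2)ccc1O | intermediate
9 | paratocarpin B, (E)-1-(5-hydroxy-2,2-dimethyl-2H-chromen-6-yl)-3-[4-hydroxy-3-(3-methylbut-2-en-1-yl)phenyl]prop-2-en-1-one | CC(C)=CCc1cc(/C=C/C(=O)c2ccc3c(c2O)C=CC(C)(C)O3)ccc1O | target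

## Step count and risks

Total step count: 4. Longest linear sequence: 3 (step 1 or step 2, then step 3, then step 4).

**Step 4 (highest risk).** The ring B ortho-prenylphenol may be dehydrogenated competitively, giving the ring B chromene isomer and the bis-chromene. Fallback: the same dehydrogenative oxa-6π closure is done before ring B is present. Setting out from 3, DDQ (1.1 equiv, benzene, 80 °C) gives 1-(5-hydroxy-2,2-dimethyl-2H-chromen-6-yl)ethan-1-one F1. Condensation of F1 with 5 (LiN(SiMe3)2, 3.5 equiv, THF, −78 °C → rt; then 1 M HCl) comes back to the route at 9.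

**Step 3.** The phenoxide of 5 is a poor electrophile, so conversion may stall or the product may be lost on work-up. Fallback: mask the acidic phenols. Setting out from 3 and 5, chloromethyl methyl ether with K2CO3 in acetone converts 3 into 1-[2-hydroxy-4-(methoxymethoxy)-3-(3-methylbut-2-en-1-yl)phenyl]ethan-1-one F2 (the chelated 2-OH stays free) and 5 into 4-(methoxymethoxy)-3-(3-methylbut-2-en-1-yl)benzaldehyde F3. KOH in EtOH/H2O at rt then condenses them to (E)-1-[2-hydroxy-4-(methoxymethoxy)-3-(3-methylbut-2-en-1-yl)phenyl]-3-[4-(methoxymethoxy)-3-(3-methylbut-2-en-1-yl)phenyl]prop-2-en-1-one F4. A catalytic amount of conc. HCl in MeOH at rt (kept mild to avoid chroman or flavanone formation) removes both acetals and comes back to the route at 7.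

**Step 1.** Direct C-prenylation may give too little of the 3-isomer against the 5-prenyl, diprenyl and O-prenyl products. Fallback: deliver the prenyl group by a sigmatropic shift. Setting out from 1, 3-chloro-3-methylbut-1-yne (K2CO3, KI, acetone, reflux) etherifies the non-chelated 4-OH to give 1-[2-hydroxy-4-(2-methylbut-3-yn-2-yloxy)phenyl]ethan-1-one F5. Semihydrogenation (H2, Pd/CaCO3 poisoned with Pb(OAc)2, quinoline, EtOAc) gives 1-[2-hydroxy-4-(2-methylbut-3-en-2-yloxy)phenyl]ethan-1-one F6. Heating in N,N-diethylaniline at 130 °C triggers an aromatic Claisen rearrangement that puts the prenyl group on C3, the ortho carbon favoured by bond fixation in the chelated ketone, and comes back to the route at 3.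

## Further compounds

F1 | step 4 | 1-(5-hydroxy-2,2-dimethyl-2H-chromen-6-yl)ethan-1-one | CC(=O)c1ccc2OC(C)(C)C=Cc2c1O
F2 | step 3 | 1-[2-hydroxy-4-(methoxymethoxy)-3-(3-methylbut-2-en-1-yl)phenyl]ethan-1-one | CC(=O)c1ccc(OCOC)c(CC=C(C)C)c1O
F3 | step 3 | 4-(methoxymethoxy)-3-(3-methylbut-2-en-1-yl)benzaldehyde | CC(C)=CCc1cc(C=O)ccc1OCOC
F4 | step 3 | (E)-1-[2-hydroxy-4-(methoxymethoxy)-3-(3-methylbut-2-en-1-yl)phenyl]-3-[4-(methoxymethoxy)-3-(3-methylbut-2-en-1-yl)phenyl]prop-2-en-1-one | CC(C)=CCc1cc(/C=C/C(=O)c2ccc(OCOC)c(CC=C(C)C)c2O)ccc1OCOC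
F5 | step 1 | 1-[2-hydroxy-4-(2-methylbut-3-yn-2-yloxy)phenyl]ethan-1-one | CC(=O)c1ccc(OC(C)(C)C#C)cc1O
F6 | step 1 | 1-[2-hydroxy-4-(2-methylbut-3-en-2-yloxy)phenyl]ethan-1-one | CC(=O)c1ccc(OC(C)(C)C=C)cc1O
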